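Assumption: side-chain atoms are numbered C1–C16 from the benzylic carbon; the single stereocentre (C11) is R, as read from the SMILES; geranyl acetate, prenyl chloride, prenyl bromide and 4-methoxy-2-methylphenol are bought.

**Retrosynthetic overview**

- Key disconnection C12–O: the C12 carbonyl oxygen is put on the E-methyl of geranyl acetate by allylic C–H oxygenation; geranyl acetate then supplies C5–C12, both methyl branches, the 6E alkene and the C5 oxygen.
- C11 stereocentre: enantioselective redox isomerization of the resulting 2-methyl allylic alcohol to the (R)-2-methyl aldehyde (proposed new method).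
- C12–C13 and C4–C5: two alpha-selective allylbarium additions (prenyl, then the aryl-bearing E-allyl unit) to the C12 aldehyde and the C5 enal.
- Aryl allyl unit: ortho C-prenylation of 4-methoxy-2-methylphenol, a second allylic oxygenation (C4–O), then OH to Cl.
- End game: double alcohol oxidation and desilylation; no ring is formed at any stage (the benzene ring is bought intact).

**Route**

Step 1
Reactants: 1 geranyl acetate, (2E)-3,7-dimethylocta-2,6-dien-1-yl acetate
Product: 2 (2E,6E)-8-hydroxy-3,7-dimethylocta-2,6-dien-1-yl acetate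
Conditions: SeO2 (10 mol %), t-BuOOH (3 equiv), salicylic acid (10 mol %), CH2Cl2, 23 °C
Reagents that add atoms: tert-butyl hydroperoxide, CC(C)(C)OO (its oxygen atom, relayed by SeO2, O=[Se]=O)
Why: Sharpless SeO2/t-BuOOH allylic oxidation (ene reaction then [2,3]-sigmatropic shift) oxygenates the E-methyl of the electron-rich terminal alkene, the 2,3-alkene being deactivated by the allylic acetate, so the C8–O bond (the future C12 carbonyl oxygen) forms with E geometry.

Step 2
Reactants: 2 (2E,6E)-8-hydroxy-3,7-dimethylocta-2,6-dien-1-yl acetate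
Product: 3 (2E,7R)-3,7-dimethyl-8-oxooct-2-en-1-yl acetate
Conditions: [Ir(cod)(L)]BArF (5 mol %; L = 4-tert-butyl-2-[2-(di-1-adamantylphosphino)phenyl]-4,5-dihydrooxazole, antipode picked in a pilot run to give 7R; BArF = B[3,5-(CF3)2C6H3]4), H2 (1 atm, 1 min) then degas, THF, 23 °C; used crude
Reagents that add atoms: none
Why: Proposed new method: the H2-activated cationic iridium dihydride binds the free primary allylic alcohol, takes off the carbinol hydrogen to give an iridium-bound 2-methyl enal/enol and returns hydride to C6 and then to C7 from one face fixed by the bulky chiral P,N ligand before the enol leaves the metal, so that C7 (the future C11) is set as R while the 2,3-alkene, which carries only an acetate and cannot chelate, is untouched; the closest known reaction type is the iridium-catalysed enantioselective redox isomerization of 3,3-disubstituted primary allylic alcohols to beta-chiral aldehydes (and the OH-directed Noyori hydrogenation), which has not been shown to control a stereocentre alpha to the new aldehyde.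

Step 3
Reactants: 3 (2E,7R)-3,7-dimethyl-8-oxooct-2-en-1-yl acetate; 4 prenyl chloride, 1-chloro-3-methylbut-2-ene
Product: 7 (2E,7R)-3,7,11-trimethyldodeca-2,10-diene-1,8-diol, via prenylbarium chloride 5 (not isolated), via hydroxy acetate 6 (not isolated)
Conditions: activated Ba (from BaI2, lithium biphenylide, THF), 4, −78 °C; then 3, −78 °C, 30 min; aq NH4Cl; crude, K2CO3 (20 mol %), MeOH, 23 °C
Reagents that add atoms: none
Why: Yamamoto allylbarium addition, in which prenylbarium chloride attacks the aldehyde through its unsubstituted alpha carbon at −78 °C (no allylic transposition, too fast for enolisation at C7), gives the linear homoallylic alcohol as a C8 epimer mixture that does not matter because C8 becomes a ketone, and K2CO3/MeOH transesterification then frees the primary alcohol.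

Step 4
Reactants: 7 (2E,7R)-3,7,11-trimethyldodeca-2,10-diene-1,8-diol
Product: 8 (2E,7R)-8-hydroxy-3,7,11-trimethyldodeca-2,10-dienal
Conditions: activated MnO2 (15 equiv), CH2Cl2, 23 °C
Reagents that add atoms: none
Why: MnO2 allylic oxidation converts only the primary allylic alcohol into the E-enal and leaves the homoallylic secondary alcohol and C7 untouched.

Step 5
Reactants: 9 4-methoxy-2-methylphenol; 10 prenyl bromide, 1-bromo-3-methylbut-2-ene
Product: 11 4-methoxy-2-methyl-6-(3-methylbut-2-en-1-yl)phenol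
Conditions: NaH (1.05 equiv), toluene, 0 °C; then 10, 23 °C, 16 h
Reagents that add atoms: none
Why: Ortho C-alkylation of a sodium phenoxide held as a tight ion pair in a non-polar solvent (Claisen-type C-allylation) puts the prenyl group on the only free ortho carbon, the para position being blocked by OMe.

Step 6
Reactants: 11 4-methoxy-2-methyl-6-(3-methylbut-2-en-1-yl)phenol
Product: 12 tert-butyl[4-methoxy-2-methyl-6-(3-methylbut-2-en-1-yl)phenoxy]dimethylsilane
Conditions: TBSCl, imidazole, DMAP (5 mol %), DMF, 40 °C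
Reagents that add atoms: tert-butyldimethylsilyl chloride, CC(C)(C)[Si](C)(C)Cl
Why: Corey silylation masks the phenol against the organobarium and oxidation steps that follow.

Step 7
Reactants: 12 tert-butyl[4-methoxy-2-methyl-6-(3-methylbut-2-en-1-yl)phenoxy]dimethylsilane
Product: 13 (2E)-4-[2-(tert-butyldimethylsilyloxy)-5-methoxy-3-methylphenyl]-2-methylbut-2-en-1-ol
Conditions: SeO2 (20 mol %), t-BuOOH (3 equiv), salicylic acid (10 mol %), CH2Cl2, 23 °C
Reagents that add atoms: tert-butyl hydroperoxide, CC(C)(C)OO (its oxygen atom, relayed by SeO2, O=[Se]=O)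
Why: A second Sharpless SeO2/t-BuOOH allylic oxidation hydroxylates the E-methyl of the prenyl group (ene/[2,3] sequence), which fixes the E geometry of the future C2=C3 alkene.

Step 8
Reactants: 13 (2E)-4-[2-(tert-butyldimethylsilyloxy)-5-methoxy-3-methylphenyl]-2-methylbut-2-en-1-ol
Product: 14 tert-butyl{2-[(2E)-4-chloro-3-methylbut-2-en-1-yl]-4-methoxy-6-methylphenoxy}dimethylsilane
Conditions: PPh3, CCl4, 60 °C
Reagents that add atoms: carbon tetrachloride, ClC(Cl)(Cl)Cl
Why: Appel chlorination turns the primary allylic alcohol into the chloride by SN2 displacement without allylic transposition or E/Z loss, as in the preparation of geranyl chloride.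

Step 9
Reactants: 8 (2E,7R)-8-hydroxy-3,7,11-trimethyldodeca-2,10-dienal; 14 tert-butyl{2-[(2E)-4-chloro-3-methylbut-2-en-1-yl]-4-methoxy-6-methylphenoxy}dimethylsilane
Product: 18 (2E,6E,11R)-1-[2-(tert-butyldimethylsilyloxy)-5-methoxy-3-methylphenyl]-3,7,11,15-tetramethylhexadeca-2,6,14-triene-5,12-diol, via TMS ether 15 (not isolated), via allylbarium chloride 16 (not isolated), via silylated adduct 17 (not isolated)
Conditions: 8, hexamethyldisilazane (0.6 equiv), TMSCl (2 mol %), CH2Cl2, 23 °C, evaporate; 14 (1.2 equiv), activated Ba (from BaI2, lithium biphenylide, THF), −78 °C; add 15, −78 °C, 30 min; citric acid, MeOH–H2O, 0 °C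
Reagents that add atoms: none
Why: Transient TMS protection removes the acidic OH, and the E-allylbarium made from 14 adds 1,2 to the enal through its alpha carbon with retention of alkene geometry (Yamamoto allylbarium addition), forming C4–C5 as a C5 epimer mixture that the next oxidation removes, before citric acid cleaves the TMS ether.

Step 10
Reactants: 18 (2E,6E,11R)-1-[2-(tert-butyldimethylsilyloxy)-5-methoxy-3-methylphenyl]-3,7,11,15-tetramethylhexadeca-2,6,14-triene-5,12-diol
Product: 19 (2E,6E,11R)-1-[2-(tert-butyldimethylsilyloxy)-5-methoxy-3-methylphenyl]-3,7,11,15-tetramethylhexadeca-2,6,14-triene-5,12-dione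
Conditions: Dess–Martin periodinane (2.6 equiv), pyridine, CH2Cl2, 0 to 23 °C
Reagents that add atoms: none
Why: Dess–Martin oxidation under pyridine buffering converts both secondary alcohols into ketones without moving the beta,gamma-alkenes into conjugation or epimerising C11.

Step 11
Reactants: 19 (2E,6E,11R)-1-[2-(tert-butyldimethylsilyloxy)-5-methoxy-3-methylphenyl]-3,7,11,15-tetramethylhexadeca-2,6,14-triene-5,12-dione
Product: 20 (2E,6E,11R)-1-(2-hydroxy-5-methoxy-3-methylphenyl)-3,7,11,15-tetramethylhexadeca-2,6,14-triene-5,12-dione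
Conditions: TBAF, AcOH (1:1), THF, 0 °C, 15 min
Reagents that add atoms: none
Why: Acetic acid-buffered fluoride desilylation cleaves the aryl silyl ether quickly at 0 °C while the medium stays too weakly basic to epimerise C11 or conjugate the skipped enones.

**Compound list**

1 | geranyl acetate, (2E)-3,7-dimethylocta-2,6-dien-1-yl acetate | CC(=O)OC/C=C(\C)CCC=C(C)C | starting material
2 | (2E,6E)-8-hydroxy-3,7-dimethylocta-2,6-dien-1-yl acetate | CC(=O)OC/C=C(\C)CC/C=C(\C)CO | intermediate
3 | (2E,7R)-3,7-dimethyl-8-oxooct-2-en-1-yl acetate | CC(=O)OC/C=C(\C)CCC[C@@H](C)C=O | intermediate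
4 | prenyl chloride, 1-chloro-3-methylbut-2-ene | CC(C)=CCCl | starting material
5 | prenylbarium chloride, chlorido(3-methylbut-2-en-1-yl)barium | CC(C)=CC[Ba]Cl | intermediate
6 | (2E,7R)-8-hydroxy-3,7,11-trimethyldodeca-2,10-dien-1-yl acetate (C8 epimers) | CC(=O)OC/C=C(\C)CCC[C@@H](C)C(O)CC=C(C)C | intermediate
7 | (2E,7R)-3,7,11-trimethyldodeca-2,10-diene-1,8-diol (C8 epimers) | OC/C=C(\C)CCC[C@@H](C)C(O)CC=C(C)C | intermediate
8 | (2E,7R)-8-hydroxy-3,7,11-trimethyldodeca-2,10-dienal (C8 epimers) | O=C/C=C(\C)CCC[C@@H](C)C(O)CC=C(C)C | intermediate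
9 | 4-methoxy-2-methylphenol | COc1ccc(O)c(C)c1 | starting material
10 | prenyl bromide, 1-bromo-3-methylbut-2-ene | CC(C)=CCBr | starting material
11 | 4-methoxy-2-methyl-6-(3-methylbut-2-en-1-yl)phenol | COc1cc(C)c(O)c(CC=C(C)C)c1 | intermediate
12 | tert-butyl[4-methoxy-2-methyl-6-(3-methylbut-2-en-1-yl)phenoxy]dimethylsilane | COc1cc(C)c(O[Si](C)(C)C(C)(C)C)c(CC=C(C)C)c1 | intermediate
13 | (2E)-4-[2-(tert-butyldimethylsilyloxy)-5-methoxy-3-methylphenyl]-2-methylbut-2-en-1-ol | COc1cc(C)c(O[Si](C)(C)C(C)(C)C)c(C/C=C(\C)CO)c1 | intermediate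
14 | tert-butyl{2-[(2E)-4-chloro-3-methylbut-2-en-1-yl]-4-methoxy-6-methylphenoxy}dimethylsilane | COc1cc(C)c(O[Si](C)(C)C(C)(C)C)c(C/C=C(\C)CCl)c1 | intermediate
15 | (2E,7R)-3,7,11-trimethyl-8-(trimethylsilyloxy)dodeca-2,10-dienal (C8 epimers) | O=C/C=C(\C)CCC[C@@H](C)C(O[Si](C)(C)C)CC=C(C)C | intermediate
16 | chlorido{(2E)-4-[2-(tert-butyldimethylsilyloxy)-5-methoxy-3-methylphenyl]-2-methylbut-2-en-1-yl}barium | COc1cc(C)c(O[Si](C)(C)C(C)(C)C)c(C/C=C(\C)C[Ba]Cl)c1 | intermediate
17 | (2E,6E,11R)-1-[2-(tert-butyldimethylsilyloxy)-5-methoxy-3-methylphenyl]-3,7,11,15-tetramethyl-12-(trimethylsilyloxy)hexadeca-2,6,14-trien-5-ol (C5, C12 epimers) | COc1cc(C)c(O[Si](C)(C)C(C)(C)C)c(C/C=C(\C)CC(O)/C=C(\C)CCC[C@@H](C)C(O[Si](C)(C)C)CC=C(C)C)c1 | intermediate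
18 | (2E,6E,11R)-1-[2-(tert-butyldimethylsilyloxy)-5-methoxy-3-methylphenyl]-3,7,11,15-tetramethylhexadeca-2,6,14-triene-5,12-diol (C5, C12 epimers) | COc1cc(C)c(O[Si](C)(C)C(C)(C)C)c(C/C=C(\C)CC(O)/C=C(\C)CCC[C@@H](C)C(O)CC=C(C)C)c1 | intermediate
19 | (2E,6E,11R)-1-[2-(tert-butyldimethylsilyloxy)-5-methoxy-3-methylphenyl]-3,7,11,15-tetramethylhexadeca-2,6,14-triene-5,12-dione | COc1cc(C)c(O[Si](C)(C)C(C)(C)C)c(C/C=C(\C)CC(=O)/C=C(\C)CCC[C@@H](C)C(=O)CC=C(C)C)c1 | intermediate
20 | (2E,6E,11R)-1-(2-hydroxy-5-methoxy-3-methylphenyl)-3,7,11,15-tetramethylhexadeca-2,6,14-triene-5,12-dione | COc1cc(C)c(O)c(C/C=C(\C)CC(=O)/C=C(\C)CCC[C@@H](C)C(=O)CC=C(C)C)c1 | target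

**Step count and risks**

Total step count: 11. Longest linear sequence: 7 steps (steps 1, 2, 3, 4, 9, 10, 11 from geranyl acetate; the aryl branch, steps 5–8 then 9–11, is equally long).

Steps most likely to fail:

Step 2 (the proposed new isomerization). The tertiary alkyl–iridium intermediate may form slowly, the enol may leave the metal before hydride return (low ee), or the alpha-chiral aldehyde may racemise on the catalyst. The fallback sets out from 2. Hydroxyl-directed Noyori hydrogenation with Ru(OAc)2[(R)-BINAP] (1 mol %), H2 (50 atm), MeOH, 23 °C reduces only the alkene next to the free hydroxyl; the (R)-ligand is predicted from the geraniol facial model, and the antipode is used if the sense turns out reversed. This gives (2E,7R)-8-hydroxy-3,7-dimethyloct-2-en-1-yl acetate F1. Parikh–Doering oxidation of F1 (SO3·pyridine, DMSO, iPr2NEt, 0 °C) then gives the aldehyde, and the fallback comes back to the route at 3.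

Step 3. The organobarium may enolise aldehyde 3 (loss of ee at C7), attack the acetate, or give some gamma (reverse-prenyl) adduct. The fallback sets out from 4 and 3 and uses a Lewis-acid SE2′ reaction in place of an allyl anion. Magnesium in THF converts 4 into prenylmagnesium chloride F2, which TMSCl silylates at the tertiary terminus to give trimethyl(2-methylbut-3-en-2-yl)silane F3. Hosomi–Sakurai reaction of F3 with 3 (BF3·OEt2, CH2Cl2, −78 °C) proceeds with allylic transposition and therefore delivers the linear prenyl carbinol. The fallback comes back to the route at 6, which is methanolysed to 7 as in step 3.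

Step 9. The beta-methyl, gamma-monosubstituted allylbarium may give a lower alpha/gamma ratio than prenyl, lose E geometry or add sluggishly. The fallback sets out from 14 and 8 and uses sulfone umpolung. PhSO2Na in DMF converts 14 into tert-butyl{4-methoxy-2-methyl-6-[(2E)-3-methyl-4-(phenylsulfonyl)but-2-en-1-yl]phenoxy}dimethylsilane F4. n-BuLi in THF at −78 °C gives the alpha-lithio sulfone F5. Of 2.2 equivalents of F5, the first deprotonates the hydroxyl of 8 and the second adds to the aldehyde through the sulfonyl-bearing carbon to give (2E,6E,11R)-1-[2-(tert-butyldimethylsilyloxy)-5-methoxy-3-methylphenyl]-3,7,11,15-tetramethyl-4-(phenylsulfonyl)hexadeca-2,6,14-triene-5,12-diol F6. Dess–Martin oxidation gives the corresponding 4-(phenylsulfonyl)hexadeca-2,6,14-triene-5,12-dione F7. Reductive desulfonylation of this beta-keto sulfone with SmI2 in THF–MeOH at −78 °C brings the fallback back to the route at 19.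

Further compounds
F1 | step 2 | (2E,7R)-8-hydroxy-3,7-dimethyloct-2-en-1-yl acetate | CC(=O)OC/C=C(\C)CCC[C@@H](C)CO
F2 | step 3 | prenylmagnesium chloride, chlorido(3-methylbut-2-en-1-yl)magnesium | CC(C)=CC[Mg]Cl
F3 | step 3 | trimethyl(2-methylbut-3-en-2-yl)silane | C=CC(C)(C)[Si](C)(C)C
F4 | step 9 | tert-butyl{4-methoxy-2-methyl-6-[(2E)-3-methyl-4-(phenylsulfonyl)but-2-en-1-yl]phenoxy}dimethylsilane | COc1cc(C)c(O[Si](C)(C)C(C)(C)C)c(C/C=C(\C)CS(=O)(=O)c2ccccc2)c1
F5 | step 9 | alpha-lithio derivative of F4, {(2E)-4-[2-(tert-butyldimethylsilyloxy)-5-methoxy-3-methylphenyl]-2-methyl-1-(phenylsulfonyl)but-2-en-1-yl}lithium | COc1cc(C)c(O[Si](C)(C)C(C)(C)C)c(C/C=C(\C)C([Li])S(=O)(=O)c2ccccc2)c1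
F6 | step 9 | (2E,6E,11R)-1-[2-(tert-butyldimethylsilyloxy)-5-methoxy-3-methylphenyl]-3,7,11,15-tetramethyl-4-(phenylsulfonyl)hexadeca-2,6,14-triene-5,12-diol | COc1cc(C)c(O[Si](C)(C)C(C)(C)C)c(C/C=C(\C)C(S(=O)(=O)c2ccccc2)C(O)/C=C(\C)CCC[C@@H](C)C(O)CC=C(C)C)c1
F7 | step 9 | (2E,6E,11R)-1-[2-(tert-butyldimethylsilyloxy)-5-methoxy-3-methylphenyl]-3,7,11,15-tetramethyl-4-(phenylsulfonyl)hexadeca-2,6,14-triene-5,12-dione | COc1cc(C)c(O[Si](C)(C)C(C)(C)C)c(C/C=C(\C)C(S(=O)(=O)c2ccccc2)C(=O)/C=C(\C)CCC[C@@H](C)C(=O)CC=C(C)C)c1
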